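**Retrosynthetic overview**
1. Numbering is that of benzofuran: ring A is the 2,4-dihydroxyphenyl on C2, ring B the 3,5-dihydroxyphenyl on C3, ring C the fused benzene, ring D the 4-hydroxyphenyl ending the C6 ethyl chain.
2. The strategy rests on ring C, a 1,2,3,5-tetrasubstituted benzene whose crowded C3a lies between the oxygen-bearing C4 and C7a and is fused to the dihydrofuran. Ring C is therefore built from pyridazine C3–C6 plus two alkyne carbons instead of being substituted.
3. Key disconnection: bonds C7a–C3a and C5–C4, made by an intramolecular pyridazine/alkynylboronate (4+2) cycloaddition with loss of N2. Ring C and the dihydrofuran ring form together and last; rings A, B and D are bought.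
4. After the key step: C4–B is oxidised to C4–OH, then one hydrogenolysis removes the five benzyl ethers and the C5 chlorine. Before it: alkyne C–H borylation, and SNAr etherification of anti alcohol 10 with dichloropyridazine 3 (Minisci product of 1 and 2).
5. The C2/C3 stereodiad comes from anti-selective addition of a chiral ring B allenylzinc (from resolved S mesylate 7) to ring A aldehyde 8.

Key step: step 8

Remark: all phenols are carried as benzyl ethers (the three aryl building blocks are commercial in this form), because the benzylic C2–O bond of a 2-aryl-2,3-dihydrobenzofuran would be ionised by a Lewis-acidic ether cleavage; neutral hydrogenolysis removes them together with the C5 chlorine.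

**Step 1**
Reactants: 1 3,6-dichloropyridazine; 2 3-[4-(benzyloxy)phenyl]propanoic acid
Product: 3 4-{2-[4-(benzyloxy)phenyl]ethyl}-3,6-dichloropyridazine
Conditions: AgNO3 (0.3 equiv), (NH4)2S2O8 (2.5 equiv), CF3CO2H (1 equiv), MeCN/H2O, 70 °C
Reagents that add atoms: none
Why: Minisci reaction, in which silver-catalysed persulfate decarboxylation of 2 gives the nucleophilic 2-arylethyl radical that adds to the protonated symmetrical dichloropyridazine (C4 and C5 are equivalent, so only one regioisomer can form), the standard way to 4-alkyl-3,6-dichloropyridazines.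

**Step 2**
Reactants: 4 3,5-bis(benzyloxy)benzaldehyde
Product: 5 rac-1-[3,5-bis(benzyloxy)phenyl]prop-2-yn-1-ol
Conditions: HC≡CMgBr (0.5 M in THF), THF, 0 °C → rt; aq NH4Cl
Reagents that add atoms: ethynylmagnesium bromide, C#C[Mg]Br
Why: Grignard 1,2-addition of an acetylide to a non-enolisable aryl aldehyde, giving the racemic propargylic alcohol that is resolved in step 3.

**Step 3**
Reactants: 5 rac-1-[3,5-bis(benzyloxy)phenyl]prop-2-yn-1-ol
Product: 6 (S)-1-[3,5-bis(benzyloxy)phenyl]prop-2-yn-1-ol
Conditions: Novozym 435 (immobilised Candida antarctica lipase B), vinyl acetate, MTBE, 30 °C, stopped near 50% conversion; chromatography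
Reagents that add atoms: none
Why: Lipase-catalysed kinetic resolution by irreversible transesterification, in which the empirical rule for secondary alcohols (large aryl, small ethynyl) predicts acetylation of the R alcohol, leaving the S alcohol 6, whose configuration is to be confirmed by Mosher analysis before use.

**Step 4**
Reactants: 6 (S)-1-[3,5-bis(benzyloxy)phenyl]prop-2-yn-1-ol
Product: 7 (S)-1-[3,5-bis(benzyloxy)phenyl]prop-2-yn-1-yl methanesulfonate
Conditions: MsCl, Et3N, CH2Cl2, –78 → –40 °C; cold aqueous work-up, used at once without purification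
Reagents that add atoms: methanesulfonyl chloride, CS(=O)(=O)Cl
Why: O-Sulfonylation with retention at carbon, and since the two meta benzyloxy groups do not stabilise a benzylic cation the mesylate should survive cold work-up and immediate use.

**Step 5**
Reactants: 7 (S)-1-[3,5-bis(benzyloxy)phenyl]prop-2-yn-1-yl methanesulfonate; 8 2,4-bis(benzyloxy)benzaldehyde
Product: 10 (1S,2R)-1-[2,4-bis(benzyloxy)phenyl]-2-[3,5-bis(benzyloxy)phenyl]but-3-yn-1-ol (anti), via allenyl(ethyl)zinc 9 (not isolated)
Conditions: Pd(OAc)2 (5 mol %), PPh3 (5 mol %), Et2Zn (3 equiv), THF, –78 → –20 °C; aq NH4Cl; chromatographic removal of the minor syn isomer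
Reagents that add atoms: none
Why: Marshall propargylation, in which zerovalent palladium opens the mesylate anti-SN2' to an allenylpalladium that transmetallates to allenylzinc 9, which adds to the aldehyde through a closed syn-SE2' transition state, so the propargylic centre (future C3) is set by net inversion of the mesylate centre through the allene axis and the carbinol centre (future C2) by the anti preference of the cyclic transition state.

**Step 6**
Reactants: 10 (1S,2R)-1-[2,4-bis(benzyloxy)phenyl]-2-[3,5-bis(benzyloxy)phenyl]but-3-yn-1-ol; 3 4-{2-[4-(benzyloxy)phenyl]ethyl}-3,6-dichloropyridazine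
Product: 12 4-{2-[4-(benzyloxy)phenyl]ethyl}-6-{[(1S,2R)-1-[2,4-bis(benzyloxy)phenyl]-2-[3,5-bis(benzyloxy)phenyl]but-3-yn-1-yl]oxy}-3-chloropyridazine, via sodium alkoxide 11 (not isolated)
Conditions: NaH (1.0 equiv), THF, 0 °C; then 3 (1.1 equiv), 0 °C → rt
Reagents that add atoms: none
Why: SNAr (addition–elimination) of the alkoxide, which should attack the chloride remote from the alkyl chain because that carbon is less hindered and not deactivated by an ortho alkyl group, as in known etherifications of 4-alkyl-3,6-dichloropyridazines, while the carbinol C–O bond is untouched so its configuration is kept.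

**Step 7**
Reactants: 12 the homopropargyl pyridazinyl ether
Product: 15 4-{2-[4-(benzyloxy)phenyl]ethyl}-6-{[(1S,2S)-1-[2,4-bis(benzyloxy)phenyl]-2-[3,5-bis(benzyloxy)phenyl]-4-(4,4,5,5-tetramethyl-1,3,2-dioxaborolan-2-yl)but-3-yn-1-yl]oxy}-3-chloropyridazine (same spatial arrangement as 12; the C2 descriptor changes only because boron raises the rank of the alkynyl group), via lithium acetylide 13 (not isolated), via lithium alkynylborate 14 (not isolated)
Conditions: LiN(iPr)2 (1.05 equiv), THF, –78 °C; iPrOBpin (1.2 equiv), –78 °C; HCl in Et2O (2.1 equiv), –78 °C → rt; filtration under argon, evaporation, used crude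
Reagents that add atoms: 2-isopropoxy-4,4,5,5-tetramethyl-1,3,2-dioxaborolane, CC(C)OB1OC(C)(C)C(C)(C)O1
Why: Deprotonation of the terminal alkyne (the most acidic C–H) and trapping of the acetylide with the borate ester, followed by collapse of the ate complex with anhydrous HCl, is the standard synthesis of alkynyl pinacol boronates, and the amide base at –78 °C is non-nucleophilic toward the chloropyridazine.

**Step 8 (key step)**
Reactants: 15 the alkynylboronate-tethered chloropyridazine
Product: 17 (2S,3S)-2-[2,4-bis(benzyloxy)phenyl]-3-[3,5-bis(benzyloxy)phenyl]-6-{2-[4-(benzyloxy)phenyl]ethyl}-5-chloro-4-(4,4,5,5-tetramethyl-1,3,2-dioxaborolan-2-yl)-2,3-dihydro-1-benzofuran (trans), via diazabicyclooctatriene adduct 16 (not isolated)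
Conditions: o-dichlorobenzene (0.02 M, dry, degassed), 180 °C, sealed vessel, argon, no base
Reagents that add atoms: none
Why: Intramolecular inverse-electron-demand Diels–Alder reaction, in which the electron-poor chloropyridazine reacts as the 4π component through its two carbons next to nitrogen with the tethered alkynylboronate as the 2π component, giving the 2,3-diazabicyclo[2.2.2]octatriene 16, which loses N2 in an irreversible retro-(4+2) step that aromatises ring C. The closest known reactions are the thermal cyclisations of 3-chloro-6-(but-3-ynyloxy)pyridazines to 2,3-dihydrobenzofurans and the cycloadditions of alkynyl pinacol boronates with tetrazines and 2-pyrones to aryl boronates. Ring C is closed by the cycloaddition/cycloreversion pair (bonds C7a–C3a and C5–C4), and the dihydrofuran ring is closed by the same C7a–C3a bond because O1, C2 and C3 are the three-atom tether, so a fused five-membered ring results from the intramolecular mode. No stereocentre is formed, and C2 and C3 are carried over unchanged because the medium is neutral and aprotic, so the acidic C3–H is not exchanged. The selectivity needed is regiochemical (boron on C4, chlorine on C5, chain on C6), and the tether secures it, since only the orientation that joins the internal alkyne carbon to the oxygen-bearing pyridazine carbon is geometrically possible, while the two aryl groups on the tether favour the folded reactive rotamer.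

**Step 9**
Reactants: 17 the 4-boryl-5-chloro-2,3-dihydrobenzofuran
Product: 19 (2S,3S)-2-[2,4-bis(benzyloxy)phenyl]-3-[3,5-bis(benzyloxy)phenyl]-6-{2-[4-(benzyloxy)phenyl]ethyl}-5-chloro-2,3-dihydro-1-benzofuran-4-ol, via aryl pinacol borate 18 (not isolated)
Conditions: H2O2 (30% aq), NaOH (aq), THF, 0 °C → rt
Reagents that add atoms: hydrogen peroxide, OO
Why: Oxidation of an aryl boronate by hydroperoxide (1,2-shift of the aryl group from boron to oxygen, then hydrolysis of borate 18) gives the phenol at the carbon that carried boron, and the benzyl ethers, the aryl chloride and both stereocentres are inert.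

**Step 10**
Reactants: 19 the 5-chloro-4-hydroxy pentabenzyl ether
Product: 20 CNP0329616.1, 4-[(2S,3S)-3-(3,5-dihydroxyphenyl)-4-hydroxy-6-[2-(4-hydroxyphenyl)ethyl]-2,3-dihydro-1-benzofuran-2-yl]benzene-1,3-diol
Conditions: H2 (1–3 atm), 10% Pd/C, NaOAc (1.5 equiv), EtOAc/MeOH, rt
Reagents that add atoms: none
Why: Heterogeneous palladium-catalysed hydrogenolysis removes the five O-benzyl groups and the aryl chloride (hydrodechlorination, HCl buffered by acetate) in one operation, while the cyclic secondary benzylic C2–O bond is cleaved much more slowly than benzyl aryl ethers (as in debenzylation of flavan-type ethers), so both stereocentres should persist.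

**Compound list**
1 | 3,6-dichloropyridazine | Clc1ccc(Cl)nn1 | starting material
2 | 3-[4-(benzyloxy)phenyl]propanoic acid | OC(=O)CCc1ccc(OCc2ccccc2)cc1 | starting material
3 | 4-{2-[4-(benzyloxy)phenyl]ethyl}-3,6-dichloropyridazine | Clc1nnc(Cl)cc1CCc1ccc(OCc2ccccc2)cc1 | intermediate
4 | 3,5-bis(benzyloxy)benzaldehyde | O=Cc1cc(OCc2ccccc2)cc(OCc2ccccc2)c1 | starting material
5 | rac-1-[3,5-bis(benzyloxy)phenyl]prop-2-yn-1-ol | OC(C#C)c1cc(OCc2ccccc2)cc(OCc2ccccc2)c1 | intermediate
6 | (S)-1-[3,5-bis(benzyloxy)phenyl]prop-2-yn-1-ol | O[C@@H](C#C)c1cc(OCc2ccccc2)cc(OCc2ccccc2)c1 | intermediate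
7 | (S)-1-[3,5-bis(benzyloxy)phenyl]prop-2-yn-1-yl methanesulfonate | CS(=O)(=O)O[C@@H](C#C)c1cc(OCc2ccccc2)cc(OCc2ccccc2)c1 | intermediate
8 | 2,4-bis(benzyloxy)benzaldehyde | O=Cc1ccc(OCc2ccccc2)cc1OCc1ccccc1 | starting material
9 | (Sa)-{3-[3,5-bis(benzyloxy)phenyl]propa-1,2-dien-1-yl}(ethyl)zinc, zinc anti to the departed mesylate | CC[Zn]C([H])=[C@@]=C([H])c1cc(OCc2ccccc2)cc(OCc2ccccc2)c1 | intermediate
10 | (1S,2R)-1-[2,4-bis(benzyloxy)phenyl]-2-[3,5-bis(benzyloxy)phenyl]but-3-yn-1-ol (anti) | O[C@H](c1ccc(OCc2ccccc2)cc1OCc1ccccc1)[C@H](C#C)c1cc(OCc2ccccc2)cc(OCc2ccccc2)c1 | intermediate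
11 | sodium alkoxide of 10 | [Na+].[O-][C@H](c1ccc(OCc2ccccc2)cc1OCc1ccccc1)[C@H](C#C)c1cc(OCc2ccccc2)cc(OCc2ccccc2)c1 | intermediate
12 | 4-{2-[4-(benzyloxy)phenyl]ethyl}-6-{[(1S,2R)-1-[2,4-bis(benzyloxy)phenyl]-2-[3,5-bis(benzyloxy)phenyl]but-3-yn-1-yl]oxy}-3-chloropyridazine | Clc1nnc(O[C@H](c2ccc(OCc3ccccc3)cc2OCc2ccccc2)[C@H](C#C)c2cc(OCc3ccccc3)cc(OCc3ccccc3)c2)cc1CCc1ccc(OCc2ccccc2)cc1 | intermediate
13 | lithium acetylide of 12 (configuration as in 12) | Clc1nnc(O[C@H](c2ccc(OCc3ccccc3)cc2OCc2ccccc2)[C@H](C#C[Li])c2cc(OCc3ccccc3)cc(OCc3ccccc3)c2)cc1CCc1ccc(OCc2ccccc2)cc1 | intermediate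
14 | lithium (alkynyl)(isopropoxy)pinacolborate derived from 13 (configuration as in 12) | [Li+].Clc1nnc(O[C@H](c2ccc(OCc3ccccc3)cc2OCc2ccccc2)[C@H](C#C[B-]2(OC(C)C)OC(C)(C)C(C)(C)O2)c2cc(OCc3ccccc3)cc(OCc3ccccc3)c2)cc1CCc1ccc(OCc2ccccc2)cc1 | intermediate
15 | 4-{2-[4-(benzyloxy)phenyl]ethyl}-6-{[(1S,2S)-1-[2,4-bis(benzyloxy)phenyl]-2-[3,5-bis(benzyloxy)phenyl]-4-(pinacolboryl)but-3-yn-1-yl]oxy}-3-chloropyridazine (key-step precursor) | Clc1nnc(O[C@H](c2ccc(OCc3ccccc3)cc2OCc2ccccc2)[C@H](C#CB2OC(C)(C)C(C)(C)O2)c2cc(OCc3ccccc3)cc(OCc3ccccc3)c2)cc1CCc1ccc(OCc2ccccc2)cc1 | intermediate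
16 | 2,3-diazabicyclo[2.2.2]octa-2,5,7-triene cycloadduct of 15, fused to the oxolane ring through the oxygen-bearing bridgehead and the adjacent alkene carbon; either bridgehead diastereomer, both converge | O1[C@H](c2ccc(OCc3ccccc3)cc2OCc2ccccc2)[C@@H](c2cc(OCc3ccccc3)cc(OCc3ccccc3)c2)C2=C(B3OC(C)(C)C(C)(C)O3)C3(Cl)N=NC12C=C3CCc1ccc(OCc2ccccc2)cc1 | intermediate
17 | (2S,3S)-2-[2,4-bis(benzyloxy)phenyl]-3-[3,5-bis(benzyloxy)phenyl]-6-{2-[4-(benzyloxy)phenyl]ethyl}-5-chloro-4-(pinacolboryl)-2,3-dihydro-1-benzofuran (trans; key-step product) | C(c1ccccc1)Oc1ccc(CCc2c(Cl)c(B4OC(C)(C)C(C)(C)O4)c3c(c2)O[C@H](c2ccc(OCc4ccccc4)cc2OCc2ccccc2)[C@H]3c2cc(OCc3ccccc3)cc(OCc3ccccc3)c2)cc1 | intermediate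
18 | aryl pinacol borate (C4–O–Bpin) formed from 17 by aryl migration | C(c1ccccc1)Oc1ccc(CCc2c(Cl)c(OB4OC(C)(C)C(C)(C)O4)c3c(c2)O[C@H](c2ccc(OCc4ccccc4)cc2OCc2ccccc2)[C@H]3c2cc(OCc3ccccc3)cc(OCc3ccccc3)c2)cc1 | intermediate
19 | (2S,3S)-2-[2,4-bis(benzyloxy)phenyl]-3-[3,5-bis(benzyloxy)phenyl]-6-{2-[4-(benzyloxy)phenyl]ethyl}-5-chloro-2,3-dihydro-1-benzofuran-4-ol | C(c1ccccc1)Oc1ccc(CCc2c(Cl)c(O)c3c(c2)O[C@H](c2ccc(OCc4ccccc4)cc2OCc2ccccc2)[C@H]3c2cc(OCc3ccccc3)cc(OCc3ccccc3)c2)cc1 | intermediate
20 | CNP0329616.1, 4-[(2S,3S)-3-(3,5-dihydroxyphenyl)-4-hydroxy-6-[2-(4-hydroxyphenyl)ethyl]-2,3-dihydro-1-benzofuran-2-yl]benzene-1,3-diol | Oc1ccc(CCc2cc(O)c3c(c2)O[C@H](c2ccc(O)cc2O)[C@H]3c2cc(O)cc(O)c2)cc1 | target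

**Step count**
Total: 10 steps. Longest linear sequence: 9 steps (steps 2 to 10, from aldehyde 4); step 1 is a one-step branch.

**Three steps most likely to fail**

Step 8 (key cycloaddition). The congested boryl alkyne may react so slowly that, during prolonged heating, boron is lost by protodeborylation (adventitious water) or the benzylic pyridazinyl ether fragments by heterolysis or thermal elimination before cycloaddition. The fallback keeps the cycloaddition but replaces boron by silicon as the masked hydroxyl; it sets out from 12 and returns to the route at 19. The lithium acetylide of 12 (LiN(iPr)2, THF, –78 °C) is silylated with BnMe2SiCl to the benzyldimethylsilyl alkyne F1, which can be purified by chromatography and heated without hydrolytic loss. Thermolysis in o-dichlorobenzene (180–200 °C) should give the 4-(benzyldimethylsilyl)-5-chloro-2,3-dihydrobenzofuran F2 by the same cycloaddition and loss of N2. Tamao–Fleming oxidation (Bu4NF, THF, then H2O2, KHCO3, MeOH) converts the C4–Si bond into the C4–OH of 19.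

Step 5 (allenylzinc addition). The aryl-substituted allenylzinc may lose configurational integrity by propargyl/allenyl metallotropy before it adds to the electron-rich, slow-reacting aldehyde, and the anti preference may be eroded with an aromatic aldehyde. The fallback uses a configurationally stable, isolable allenylboron reagent; it sets out from 6 and 8 and returns at 10. Alcohol 6 is converted (ClCO2Me, pyridine, CH2Cl2, 0 °C) into the methyl carbonate F3. Copper-catalysed anti-SN2' borylation with monovalent copper (CuOtBu, Xantphos, B2pin2, THF, rt) gives the allenyl pinacol boronate F4 with the same axial configuration as 9. F4 is warmed with 8 in toluene (rt → 60 °C) and adds through a closed six-membered syn-SE2' transition state; aqueous work-up gives 10.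

Step 7 (alkyne borylation). The amide base may not discriminate fully between the alkyne C–H and the benzylic or propargylic C–H bonds or the chloropyridazine, which would lead to allene isomerisation with loss of the C3 centre, and the acid quench of the ate complex may ionise the benzylic ether. The fallback is a base-free catalytic dehydrogenative C–H borylation; it sets out from 12 and returns at 15 without a new compound. Terminal alkyne 12 is treated with pinacolborane and the cyclic (alkyl)(amino)carbene complex (CAAC)CuOTf of monovalent copper (2–3 mol %) with catalytic Et3N in benzene at rt; H2 is evolved and no acid quench is needed.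

**Further compounds**
F1 | step 8 | 6-{[(1S,2S)-4-(benzyldimethylsilyl)-1-[2,4-bis(benzyloxy)phenyl]-2-[3,5-bis(benzyloxy)phenyl]but-3-yn-1-yl]oxy}-4-{2-[4-(benzyloxy)phenyl]ethyl}-3-chloropyridazine | Clc1nnc(O[C@H](c2ccc(OCc3ccccc3)cc2OCc2ccccc2)[C@H](C#C[Si](C)(C)Cc2ccccc2)c2cc(OCc3ccccc3)cc(OCc3ccccc3)c2)cc1CCc1ccc(OCc2ccccc2)cc1
F2 | step 8 | (2S,3S)-4-(benzyldimethylsilyl)-2-[2,4-bis(benzyloxy)phenyl]-3-[3,5-bis(benzyloxy)phenyl]-6-{2-[4-(benzyloxy)phenyl]ethyl}-5-chloro-2,3-dihydro-1-benzofuran | C(c1ccccc1)Oc1ccc(CCc2c(Cl)c([Si](C)(C)Cc4ccccc4)c3c(c2)O[C@H](c2ccc(OCc4ccccc4)cc2OCc2ccccc2)[C@H]3c2cc(OCc3ccccc3)cc(OCc3ccccc3)c2)cc1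
F3 | step 5 | (S)-1-[3,5-bis(benzyloxy)phenyl]prop-2-yn-1-yl methyl carbonate | COC(=O)O[C@@H](C#C)c1cc(OCc2ccccc2)cc(OCc2ccccc2)c1
F4 | step 5 | (Sa)-2-{3-[3,5-bis(benzyloxy)phenyl]propa-1,2-dien-1-yl}-4,4,5,5-tetramethyl-1,3,2-dioxaborolane | CC1(C)OB(OC1(C)C)C([H])=[C@@]=C([H])c1cc(OCc2ccccc2)cc(OCc2ccccc2)c1
F0 | step 7 | none | none
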